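**Plan**

1. Retrosynthesis: the MOM group on the C7 oxygen and a helper chlorine on C5 are removed last. Ring C is then cut in one move across O1–C8a and C4–C4a, which leaves an aryne of ring A and an (S)-3-aryl-3-(silyloxy)propanoate. The C2 carbinol goes back to a β-keto ester.
2. Enabling feature: O1 and the C4 carbonyl carbon sit on the neighbouring ring-A carbons C8a and C4a, the pattern left when an aryne inserts between the oxygen and the acyl carbon of a β-oxy ester. C5 carries only hydrogen in the target, so a chlorine can be lodged there to steer the oxygen to C8a (beside the C8 prenyl group) and be exchanged for hydrogen afterwards.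
3. Forward, ring A: 5-chlororesorcinol is dressed by three directed lithiations (prenyl at C8, prenyl at C6, iodine at C4a). A retro-Brook shift then turns iodine into the silyl group and marks the C8a oxygen for triflation.
4. Forward, ring C: formed in one operation from aryne and alkoxide (O1–C8a, then C4–C4a); hydrodechlorination and MOM cleavage finish the synthesis.
5. Stereochemistry: the single stereocenter C2 is set by asymmetric hydrogenation of the β-keto ester, and its C–O bond is never broken afterwards.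

Key step: step 10

Assumption: the aryl β-keto ester 13 is taken to follow the usual facial sense of BINAP–ruthenium hydrogenation of β-keto esters, so that the (R)-ligand should give the (S)-alcohol; the other ligand enantiomer would be used if the sense proved opposite.

**Route**

Step 1
Reactants: 1 5-chlorobenzene-1,3-diol
Product: 2 1-chloro-3,5-bis(methoxymethoxy)benzene
Conditions: MOMCl (2.5 equiv), i-Pr2NEt, CH2Cl2, 0 °C → rt
Reagents that add atoms: chloromethyl methyl ether, COCCl
Why: Standard acetal protection of both phenols (O-alkylation), which also installs the directing groups for the lithiations that follow.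

Step 2
Reactants: 2 1-chloro-3,5-bis(methoxymethoxy)benzene
Product: 3 5-chloro-1,3-bis(methoxymethoxy)-2-(3-methylbut-2-en-1-yl)benzene
Conditions: n-BuLi, THF, −20 °C; CuBr·SMe2, −78 °C; prenyl bromide, −78 °C → rt
Reagents that add atoms: 1-bromo-3-methylbut-2-ene, CC(C)=CCBr
Why: Directed ortho-metalation should take place at the position flanked by both acetal oxygens, and the arylcopper should be allylated at the primary carbon of prenyl bromide.

Step 3
Reactants: 3 5-chloro-1,3-bis(methoxymethoxy)-2-(3-methylbut-2-en-1-yl)benzene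
Product: 4 1-chloro-3,5-bis(methoxymethoxy)-2,4-bis(3-methylbut-2-en-1-yl)benzene
Conditions: s-BuLi, TMEDA, THF, −78 °C; CuBr·SMe2; prenyl bromide, −78 → 0 °C
Reagents that add atoms: 1-bromo-3-methylbut-2-ene, CC(C)=CCBr
Why: Second directed ortho-metalation at one of the two equivalent positions between an acetal oxygen and chlorine, held at −78 °C so that the ortho-chloroaryllithium does not lose LiCl, then copper-mediated allylation as in step 2.

Step 4
Reactants: 4 1-chloro-3,5-bis(methoxymethoxy)-2,4-bis(3-methylbut-2-en-1-yl)benzene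
Product: 5 1-chloro-2-iodo-3,5-bis(methoxymethoxy)-4,6-bis(3-methylbut-2-en-1-yl)benzene
Conditions: s-BuLi, TMEDA, THF, −78 °C; iodine, −78 °C → rt
Reagents that add atoms: iodine, [I][I]
Why: The only ring hydrogen left, acidified by chlorine and the neighbouring acetal oxygen, should be lithiated (directed ortho-metalation) and quenched by iodine, which puts an exchangeable halogen on the future C4a.

Step 5
Reactants: 5 1-chloro-2-iodo-3,5-bis(methoxymethoxy)-4,6-bis(3-methylbut-2-en-1-yl)benzene
Product: 6 5-chloro-4-iodo-2,6-bis(3-methylbut-2-en-1-yl)benzene-1,3-diol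
Conditions: HCl (3 M aq.), MeOH, 40 °C
Reagents that add atoms: none
Why: Acid-catalysed acetal cleavage should free both phenols, under conditions mild enough to keep the prenyl groups from cyclising onto them.

Step 6
Reactants: 6 5-chloro-4-iodo-2,6-bis(3-methylbut-2-en-1-yl)benzene-1,3-diol
Product: 11 3-chloro-5-hydroxy-4,6-bis(3-methylbut-2-en-1-yl)-2-(trimethylsilyl)phenyl trifluoromethanesulfonate, via bis(trimethylsilyl) ether 7 (not isolated), via aryllithium 8 (not isolated), via lithium phenoxide 9 (not isolated), via silyl ether triflate 10 (not isolated)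
Conditions: HMDS, 80 °C, then evaporate; n-BuLi, THF, −78 °C; Tf2O, −78 → 0 °C; 1 M HCl, THF/MeOH, 0 °C
Reagents that add atoms: hexamethyldisilazane, C[Si](C)(C)N[Si](C)(C)C; trifluoromethanesulfonic anhydride, O=S(=O)(OS(=O)(=O)C(F)(F)F)C(F)(F)F
Why: One-pot O-silylation, iodine–lithium exchange, retro-Brook (1,3 O→C) silyl shift and triflation of the phenoxide so released, in which only the oxygen next to the lithiated carbon gives up its silyl group, so the two phenols are told apart.

Step 7
Reactants: 11 3-chloro-5-hydroxy-4,6-bis(3-methylbut-2-en-1-yl)-2-(trimethylsilyl)phenyl trifluoromethanesulfonate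
Product: 12 3-chloro-5-(methoxymethoxy)-4,6-bis(3-methylbut-2-en-1-yl)-2-(trimethylsilyl)phenyl trifluoromethanesulfonate
Conditions: MOMCl, i-Pr2NEt, CH2Cl2, 0 °C → rt
Reagents that add atoms: chloromethyl methyl ether, COCCl
Why: Fluoride-free O-alkylation should cap the remaining hindered phenol, which would otherwise add to the aryne in step 10.

Step 8
Reactants: 13 ethyl 3-(3,4-dimethoxyphenyl)-3-oxopropanoate
Product: 14 ethyl (3S)-3-(3,4-dimethoxyphenyl)-3-hydroxypropanoate
Conditions: RuCl2[(R)-BINAP](dmf)n (1 mol%), H2 (50 bar), EtOH, 80 °C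
Reagents that add atoms: none
Why: Noyori asymmetric hydrogenation of a β-keto ester, in which the chelated substrate sits in the chiral pocket of the (R)-diphosphine and hydride is delivered to one ketone face, should set the (S)-carbinol that becomes C2.

Step 9
Reactants: 14 ethyl (3S)-3-(3,4-dimethoxyphenyl)-3-hydroxypropanoate
Product: 15 ethyl (3S)-3-(3,4-dimethoxyphenyl)-3-(trimethylsilyloxy)propanoate
Conditions: TMSCl, imidazole, CH2Cl2, 0 °C
Reagents that add atoms: chlorotrimethylsilane, C[Si](C)(C)Cl
Why: O-Silylation turns the alcohol into a proton-free alkoxide precursor that the fluoride of step 10 unveils, without touching the stereocenter.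

Step 10
Reactants: 12 3-chloro-5-(methoxymethoxy)-4,6-bis(3-methylbut-2-en-1-yl)-2-(trimethylsilyl)phenyl trifluoromethanesulfonate; 15 ethyl (3S)-3-(3,4-dimethoxyphenyl)-3-(trimethylsilyloxy)propanoate
Product: 18 (2S)-5-chloro-2-(3,4-dimethoxyphenyl)-7-(methoxymethoxy)-6,8-bis(3-methylbut-2-en-1-yl)-2,3-dihydro-4H-chromen-4-one, via aryne 16 (not isolated), via potassium alkoxide 17 (not isolated)
Conditions: 12 (1.3 equiv), KF (1.1 equiv), 18-crown-6 (1.1 equiv), THF, −20 °C → rt
Reagents that add atoms: none
Why: Proposed new method: fluoride removes the aryl silyl group of 12 (triflate leaves, 3-chloroaryne 16) and the O-silyl group of 15 (alkoxide 17), 17 adds through oxygen to the aryne carbon remote from chlorine, the aryl carbanion so formed at C4a attacks the ester carbonyl and expels ethoxide, and this ethoxide is trapped by the silyl groups still present, so that about one equivalent of fluoride suffices and no free alkoxide is left to open the product by retro-oxa-Michael reaction. The closest known reaction type is the aryne annulation of methyl salicylates to xanthones (an oxygen nucleophile adds to the aryne, the aryl anion then acylates itself on the ester) together with aryne insertions into acyl–heteroatom bonds; an aliphatic, stereogenic β-oxy ester has not been used in this way. Ring C is closed at the C4–C4a bond by a 6-exo-trig attack of the aryl carbanion on the ester carbonyl, after the intermolecular O1–C8a bond has formed. No stereocenter is created: C2 is carried in from 15 and none of its bonds is broken, so the S configuration should be kept. The step needs the oxygen to add at C8a although that carbon is flanked by the C8 prenyl group, and the chlorine on C5 secures this, because a 3-haloaryne is bent so that nucleophiles add to the remote carbon and the charge develops beside the carbon–chlorine bond. It also needs acylation to outrun proton transfer and loss of chloride from the carbanion, which the proton-free silyl-masked alkoxide, the six-membered transition state and the poor leaving ability of chloride from an aryl anion should secure.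

Step 11
Reactants: 18 (2S)-5-chloro-2-(3,4-dimethoxyphenyl)-7-(methoxymethoxy)-6,8-bis(3-methylbut-2-en-1-yl)-2,3-dihydro-4H-chromen-4-one
Product: 19 (2S)-2-(3,4-dimethoxyphenyl)-7-(methoxymethoxy)-6,8-bis(3-methylbut-2-en-1-yl)-2,3-dihydro-4H-chromen-4-one
Conditions: Pd(OAc)2 (5 mol%), 2-(di-tert-butylphosphino)biphenyl (10 mol%), HCO2Na, MeOH, 60 °C
Reagents that add atoms: none
Why: Palladium-catalysed transfer hydrodechlorination (zerovalent palladium inserts into the carbon–chlorine bond activated by the ortho carbonyl, formate exchanges for chloride, CO2 is lost and the C–H bond is formed by reductive elimination) should replace the helper by hydrogen under weakly basic conditions that leave C2 and the prenyl groups alone.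

Step 12
Reactants: 19 (2S)-2-(3,4-dimethoxyphenyl)-7-(methoxymethoxy)-6,8-bis(3-methylbut-2-en-1-yl)-2,3-dihydro-4H-chromen-4-one
Product: 20 (2S)-2-(3,4-dimethoxyphenyl)-7-hydroxy-6,8-bis(3-methylbut-2-en-1-yl)-2,3-dihydro-4H-chromen-4-one
Conditions: HCl (1.25 M in MeOH), 40 °C
Reagents that add atoms: none
Why: Mild acid-catalysed acetal cleavage should free the C7 phenol without opening ring C or cyclising the flanking prenyl groups.

**Compound list**

1 | 5-chlorobenzene-1,3-diol (5-chlororesorcinol) | Oc1cc(O)cc(Cl)c1 | starting material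
2 | 1-chloro-3,5-bis(methoxymethoxy)benzene | COCOc1cc(Cl)cc(OCOC)c1 | intermediate
3 | 5-chloro-1,3-bis(methoxymethoxy)-2-(3-methylbut-2-en-1-yl)benzene | COCOc1cc(Cl)cc(OCOC)c1CC=C(C)C | intermediate
4 | 1-chloro-3,5-bis(methoxymethoxy)-2,4-bis(3-methylbut-2-en-1-yl)benzene | COCOc1cc(Cl)c(CC=C(C)C)c(OCOC)c1CC=C(C)C | intermediate
5 | 1-chloro-2-iodo-3,5-bis(methoxymethoxy)-4,6-bis(3-methylbut-2-en-1-yl)benzene | COCOc1c(I)c(Cl)c(CC=C(C)C)c(OCOC)c1CC=C(C)C | intermediate
6 | 5-chloro-4-iodo-2,6-bis(3-methylbut-2-en-1-yl)benzene-1,3-diol | Oc1c(I)c(Cl)c(CC=C(C)C)c(O)c1CC=C(C)C | intermediate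
7 | bis(trimethylsilyl) ether of 6 | C[Si](C)(C)Oc1c(I)c(Cl)c(CC=C(C)C)c(O[Si](C)(C)C)c1CC=C(C)C | intermediate
8 | [2-chloro-3,5-bis(3-methylbut-2-en-1-yl)-4,6-bis(trimethylsilyloxy)phenyl]lithium | [Li]c1c(Cl)c(CC=C(C)C)c(O[Si](C)(C)C)c(CC=C(C)C)c1O[Si](C)(C)C | intermediate
9 | lithium 3-chloro-4,6-bis(3-methylbut-2-en-1-yl)-2-(trimethylsilyl)-5-(trimethylsilyloxy)phenoxide | [Li+].[O-]c1c([Si](C)(C)C)c(Cl)c(CC=C(C)C)c(O[Si](C)(C)C)c1CC=C(C)C | intermediate
10 | 3-chloro-4,6-bis(3-methylbut-2-en-1-yl)-2-(trimethylsilyl)-5-(trimethylsilyloxy)phenyl trifluoromethanesulfonate | C[Si](C)(C)Oc1c(CC=C(C)C)c(Cl)c([Si](C)(C)C)c(OS(=O)(=O)C(F)(F)F)c1CC=C(C)C | intermediate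
11 | 3-chloro-5-hydroxy-4,6-bis(3-methylbut-2-en-1-yl)-2-(trimethylsilyl)phenyl trifluoromethanesulfonate | Oc1c(CC=C(C)C)c(Cl)c([Si](C)(C)C)c(OS(=O)(=O)C(F)(F)F)c1CC=C(C)C | intermediate
12 | 3-chloro-5-(methoxymethoxy)-4,6-bis(3-methylbut-2-en-1-yl)-2-(trimethylsilyl)phenyl trifluoromethanesulfonate | COCOc1c(CC=C(C)C)c(Cl)c([Si](C)(C)C)c(OS(=O)(=O)C(F)(F)F)c1CC=C(C)C | intermediate
13 | ethyl 3-(3,4-dimethoxyphenyl)-3-oxopropanoate | CCOC(=O)CC(=O)c1ccc(OC)c(OC)c1 | starting material
14 | ethyl (3S)-3-(3,4-dimethoxyphenyl)-3-hydroxypropanoate | CCOC(=O)C[C@H](O)c1ccc(OC)c(OC)c1 | intermediate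
15 | ethyl (3S)-3-(3,4-dimethoxyphenyl)-3-(trimethylsilyloxy)propanoate | CCOC(=O)C[C@H](O[Si](C)(C)C)c1ccc(OC)c(OC)c1 | intermediate
16 | 3-chloro-5-(methoxymethoxy)-4,6-bis(3-methylbut-2-en-1-yl)benzyne (1,2-didehydrobenzene) | ClC1=C(CC=C(C)C)C(OCOC)=C(CC=C(C)C)C#C1 | intermediate
17 | potassium (1S)-1-(3,4-dimethoxyphenyl)-3-ethoxy-3-oxopropan-1-olate | CCOC(=O)C[C@H]([O-])c1ccc(OC)c(OC)c1.[K+] | intermediate
18 | (2S)-5-chloro-2-(3,4-dimethoxyphenyl)-7-(methoxymethoxy)-6,8-bis(3-methylbut-2-en-1-yl)-2,3-dihydro-4H-chromen-4-one | COc1ccc([C@@H]2CC(=O)c3c(Cl)c(CC=C(C)C)c(OCOC)c(CC=C(C)C)c3O2)cc1OC | intermediate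
19 | (2S)-2-(3,4-dimethoxyphenyl)-7-(methoxymethoxy)-6,8-bis(3-methylbut-2-en-1-yl)-2,3-dihydro-4H-chromen-4-one | COc1ccc([C@@H]2CC(=O)c3cc(CC=C(C)C)c(OCOC)c(CC=C(C)C)c3O2)cc1OC | intermediate
20 | (2S)-2-(3,4-dimethoxyphenyl)-7-hydroxy-6,8-bis(3-methylbut-2-en-1-yl)-2,3-dihydro-4H-chromen-4-one (IN0946) | COc1ccc([C@@H]2CC(=O)c3cc(CC=C(C)C)c(O)c(CC=C(C)C)c3O2)cc1OC | target

**Step count**

Total: 12 steps. Longest linear sequence: 10 steps (steps 1 to 7, then 10 to 12); steps 8 and 9 make the second fragment.

**Steps most likely to fail, with fallbacks**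

Step 10 (proposed new method). What may go wrong:
- addition of the alkoxide to the wrong aryne carbon;
- transfer of a C3 proton to the aryl carbanion instead of acylation, followed by β-elimination;
- loss of chloride from the carbanion;
- base-induced opening of ring C with erosion of the configuration at C2.

The fallback uses known chemistry, the asymmetric conjugate arylation of a chromone. It sets out from 5 and comes back at 18.
- Iodine–magnesium exchange on 5 (i-PrMgCl·LiCl, THF, −20 °C) and acylation with N-methoxy-N-methylacetamide would give 1-[2-chloro-4,6-bis(methoxymethoxy)-3,5-bis(3-methylbut-2-en-1-yl)phenyl]ethan-1-one F1.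
- Condensation with N,N-dimethylformamide dimethyl acetal (neat, 100 °C) would give the enaminone (2E)-1-[2-chloro-4,6-bis(methoxymethoxy)-3,5-bis(3-methylbut-2-en-1-yl)phenyl]-3-(dimethylamino)prop-2-en-1-one F2.
- HCl in MeOH would remove both acetals and close the pyranone to 5-chloro-7-hydroxy-6,8-bis(3-methylbut-2-en-1-yl)-4H-chromen-4-one F3.
- MOMCl and i-Pr2NEt would give 5-chloro-7-(methoxymethoxy)-6,8-bis(3-methylbut-2-en-1-yl)-4H-chromen-4-one F4.
- Conjugate addition of 3,4-dimethoxyphenylboronic acid under Pd(OCOCF3)2 and a chiral pyridine–oxazoline ligand (t-BuPyOx, the enantiomer that gives the 2S series; NH4PF6, H2O, ClCH2CH2Cl, 60 °C) would return to 18.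

Step 11. What may go wrong:
- migration or reduction of the prenyl double bonds by palladium hydride;
- sluggish insertion into the doubly ortho-substituted carbon–chlorine bond;
- partial racemisation through base-induced ring opening during a long reaction.

The fallback is hydride-free and runs in two stages, from 18 to 19.
- Miyaura borylation (Pd2(dba)3, XPhos, bis(pinacolato)diboron, KOAc, dioxane, 90 °C) would give (2S)-2-(3,4-dimethoxyphenyl)-7-(methoxymethoxy)-6,8-bis(3-methylbut-2-en-1-yl)-5-(4,4,5,5-tetramethyl-1,3,2-dioxaborolan-2-yl)-2,3-dihydro-4H-chromen-4-one F5.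
- Protodeboronation of this ortho-acyl, doubly ortho-substituted boronate ([Ir(OMe)(cod)]2 cat., THF/H2O, 80 °C) would give 19.

Step 6. What may go wrong:
- loss of LiCl from the ortho-chloroaryllithium before the silyl shift;
- incomplete silylation of the hindered phenol;
- protodesilylation during the acidic work-up.

The fallback uses carbamate-directed ortho-silylation in place of the halogen–lithium exchange and retro-Brook sequence. It sets out from 4 and comes back at 12, so that steps 4 to 7 are bypassed.
- HCl in MeOH would give 5-chloro-2,4-bis(3-methylbut-2-en-1-yl)benzene-1,3-diol F6.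
- Isopropyl isocyanate (1.0 equiv, cat. Et3N) should carbamoylate the less hindered phenol, flanked by only one prenyl group, to give 5-chloro-3-hydroxy-2,4-bis(3-methylbut-2-en-1-yl)phenyl propan-2-ylcarbamate F7.
- MOMCl and i-Pr2NEt would give 5-chloro-3-(methoxymethoxy)-2,4-bis(3-methylbut-2-en-1-yl)phenyl propan-2-ylcarbamate F8.
- In-situ N-silylation (TBSOTf, TMEDA), lithiation of the only ring hydrogen (n-BuLi, −78 °C) and quenching with TMSCl would give 3-chloro-5-(methoxymethoxy)-4,6-bis(3-methylbut-2-en-1-yl)-2-(trimethylsilyl)phenyl propan-2-ylcarbamate F9.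
- Carbamate cleavage with Et2NH and DBU (MeCN, 40 °C) followed in the same flask by PhNTf2 would give 12.

**Further compounds**

F1 | step 10 | 1-[2-chloro-4,6-bis(methoxymethoxy)-3,5-bis(3-methylbut-2-en-1-yl)phenyl]ethan-1-one | CC(=O)c1c(Cl)c(CC=C(C)C)c(OCOC)c(CC=C(C)C)c1OCOC
F2 | step 10 | (2E)-1-[2-chloro-4,6-bis(methoxymethoxy)-3,5-bis(3-methylbut-2-en-1-yl)phenyl]-3-(dimethylamino)prop-2-en-1-one | CN(C)/C=C/C(=O)c1c(Cl)c(CC=C(C)C)c(OCOC)c(CC=C(C)C)c1OCOC
F3 | step 10 | 5-chloro-7-hydroxy-6,8-bis(3-methylbut-2-en-1-yl)-4H-chromen-4-one | O=c1ccoc2c(CC=C(C)C)c(O)c(CC=C(C)C)c(Cl)c12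
F4 | step 10 | 5-chloro-7-(methoxymethoxy)-6,8-bis(3-methylbut-2-en-1-yl)-4H-chromen-4-one | O=c1ccoc2c(CC=C(C)C)c(OCOC)c(CC=C(C)C)c(Cl)c12
F5 | step 11 | (2S)-2-(3,4-dimethoxyphenyl)-7-(methoxymethoxy)-6,8-bis(3-methylbut-2-en-1-yl)-5-(4,4,5,5-tetramethyl-1,3,2-dioxaborolan-2-yl)-2,3-dihydro-4H-chromen-4-one | COc1ccc([C@@H]2CC(=O)c3c(B4OC(C)(C)C(C)(C)O4)c(CC=C(C)C)c(OCOC)c(CC=C(C)C)c3O2)cc1OC
F6 | step 6 | 5-chloro-2,4-bis(3-methylbut-2-en-1-yl)benzene-1,3-diol | Oc1cc(Cl)c(CC=C(C)C)c(O)c1CC=C(C)C
F7 | step 6 | 5-chloro-3-hydroxy-2,4-bis(3-methylbut-2-en-1-yl)phenyl propan-2-ylcarbamate | CC(C)NC(=O)Oc1cc(Cl)c(CC=C(C)C)c(O)c1CC=C(C)C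
F8 | step 6 | 5-chloro-3-(methoxymethoxy)-2,4-bis(3-methylbut-2-en-1-yl)phenyl propan-2-ylcarbamate | CC(C)NC(=O)Oc1cc(Cl)c(CC=C(C)C)c(OCOC)c1CC=C(C)C
F9 | step 6 | 3-chloro-5-(methoxymethoxy)-4,6-bis(3-methylbut-2-en-1-yl)-2-(trimethylsilyl)phenyl propan-2-ylcarbamate | CC(C)NC(=O)Oc1c([Si](C)(C)C)c(Cl)c(CC=C(C)C)c(OCOC)c1CC=C(C)C
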